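**Plan**
- Retrosynthesis first cuts the three O–S bonds of the sulfate esters and then the C3–O bond, leaving a 7,4'-dibenzyloxy-3'-methoxyflavone.
- In that flavone, C4 is a single carbonyl carbon between C4a of ring A and the C3–C2 unit that carries ring B, and O1 sits ortho to C4a. The pyranone is therefore cut at C4a–C4, C4–C3 and O1–C2 into an ortho-iodophenol, carbon monoxide and an aryl acetylene.
- Forward, ring A (iodophenol from 3-(benzyloxy)phenol) and ring B (alkyne from O-benzylvanillin) are prepared separately, and ring C is closed last in one carbonylative coupling–annulation.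
- The 3-hydroxyl is then introduced by epoxidation and acid opening, the benzyl ethers are removed, and all three hydroxyls are sulfated.
- The target has no stereocentre; the only stereogenic intermediate is a racemic epoxide that is consumed in the step that forms it.

Key step: step 3

Remark: the target is drawn as the tris(hydrogen sulfate), so step 6 ends with cation exchange to the acid form. It should be kept cold and lyophilised at once, because aryl hydrogen sulfates hydrolyse autocatalytically.

Step 1
Reactants: 1 3-(benzyloxy)phenol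
Product: 2 5-(benzyloxy)-2-iodophenol
Conditions: I2 (1.05 equiv), NaHCO3 (1.2 equiv), THF/H2O (1:1), 0 °C → rt
Reagents that add atoms: iodine, II
Why: Electrophilic aromatic iodination of the phenoxide should go to the carbon ortho to the free hydroxyl and para to the benzyloxy group, which both oxygens activate and which is less hindered than the carbon between them, as in the corresponding iodination of 3-methoxyphenol; any para-iodo isomer is removed by chromatography.

Step 2
Reactants: 3 4-(benzyloxy)-3-methoxybenzaldehyde (O-benzylvanillin)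
Product: 4 1-(benzyloxy)-4-ethynyl-2-methoxybenzene
Conditions: dimethyl (1-diazo-2-oxopropyl)phosphonate (1.3 equiv), K2CO3 (2 equiv), MeOH/THF, 0 °C → rt
Reagents that add atoms: dimethyl (1-diazo-2-oxopropyl)phosphonate, CC(=O)C(=[N+]=[N-])P(=O)(OC)OC
Why: In this Ohira–Bestmann variant of the Seyferth–Gilbert homologation, methanolysis of the reagent releases the diazomethylphosphonate anion, which adds to the aldehyde in Horner–Wadsworth–Emmons fashion, and the diazoalkene loses dinitrogen with a 1,2-hydrogen shift to give the terminal alkyne under conditions the benzyl ether tolerates.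

Step 3
Reactants: 2 5-(benzyloxy)-2-iodophenol; 4 1-(benzyloxy)-4-ethynyl-2-methoxybenzene (1.2 equiv); 5 carbon monoxide
Product: 8 7-(benzyloxy)-2-[4-(benzyloxy)-3-methoxyphenyl]-4H-chromen-4-one, via ortho-hydroxyaryl ynone 6 (not isolated), via diethylamino enaminone 7 (not isolated)
Conditions: PdCl2(dppf) [dichloro(1,1'-bis(diphenylphosphino)ferrocene)palladium] (3 mol %), CO (20 bar), Et2NH (solvent), 120 °C, autoclave
Reagents that add atoms: none
Why: Zerovalent palladium formed from PdCl2(dppf) inserts into the carbon–iodine bond of 2, CO inserts to give an aroylpalladium species (C4a–C4), and the acetylide of 4 generated with diethylamine is transferred and reductively eliminated (C4–C3) to give ynone 6. Diethylamine then adds to the ynone to give enaminone 7, and the phenol oxygen attacks the amine-bearing β-carbon and expels diethylamine (O1–C2), closing ring C. The closest known reaction type is the palladium-catalysed carbonylative Sonogashira coupling and cyclisation of 2-iodophenols with terminal aryl acetylenes to flavones. Ring C closes in the 6-endo mode (6-endo-dig with respect to the ynone, realised as a 6-endo-trig addition–elimination on the enaminone), and no stereocentre is formed. Two selectivities are needed: carbonylative over direct coupling (which would lead on to a 2-arylbenzofuran), secured by the CO pressure, the copper-free medium and the chelating dppf ligand, and six- over five-membered closure (aurone), secured by the secondary-amine pathway. In the substrate, the free hydroxyl ortho to iodine is the only nucleophile that can reach the β-carbon, and the benzyl ethers mask the other two phenols and are inert under these conditions.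

Step 4
Reactants: 8 7-(benzyloxy)-2-[4-(benzyloxy)-3-methoxyphenyl]-4H-chromen-4-one
Product: 10 7-(benzyloxy)-2-[4-(benzyloxy)-3-methoxyphenyl]-3-hydroxy-4H-chromen-4-one, via cis-2,3-epoxyflavanone 9 (not isolated)
Conditions: dimethyldioxirane (ca. 0.07 M in acetone, 3 equiv), CH2Cl2, 0 °C → rt; evaporate; then p-TsOH·H2O (10 mol %), CH2Cl2, rt
Reagents that add atoms: dimethyldioxirane, CC1(C)OO1
Why: Dioxirane epoxidation of the flavone C2=C3 bond gives the racemic cis-fused epoxide 9, whose configuration is irrelevant because acid opens it at C2 to an oxocarbenium ion stabilised by O1 and ring B, and loss of H3 restores the pyranone as the 3-hydroxy compound; this is the known dioxirane route from flavones to flavonols, which benzyl ethers should survive at low temperature and short contact time.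

Step 5
Reactants: 10 7-(benzyloxy)-2-[4-(benzyloxy)-3-methoxyphenyl]-3-hydroxy-4H-chromen-4-one
Product: 11 3,7-dihydroxy-2-(4-hydroxy-3-methoxyphenyl)-4H-chromen-4-one (geraldol)
Conditions: H2 (1 atm), Pd/C (10 wt %), THF/MeOH, rt
Reagents that add atoms: none
Why: Catalytic hydrogenolysis of the two benzyl aryl ethers over palladium on carbon should be much faster than reduction of the fully conjugated 3-hydroxypyranone, so the triol is freed without touching the C2=C3 bond or the methyl ether.

Step 6
Reactants: 11 3,7-dihydroxy-2-(4-hydroxy-3-methoxyphenyl)-4H-chromen-4-one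
Product: 13 2-methoxy-4-[4-oxo-3,7-bis(sulfooxy)-4H-chromen-2-yl]phenyl hydrogen sulfate (the target), via tris(pyridinium) trisulfate 12 (not isolated)
Conditions: SO3·pyridine (12 equiv), pyridine, 60 °C; then Sephadex G-10 (H2O); sulfonic acid resin (H+ form), H2O, 0 °C; lyophilise
Reagents that add atoms: sulfur trioxide–pyridine complex, O=S(=O)([O-])[n+]1ccccc1
Why: O-Sulfation with excess sulfur trioxide–amine complex is the standard per-sulfation of flavonoids that lack a 5-hydroxyl; heat and excess reagent should carry the hydrogen-bonded 3-hydroxyl to completion, and cold cation exchange converts the pyridinium salt 12 into the acid form drawn for the target.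

**Compound list**
1 | 3-(benzyloxy)phenol | Oc1cccc(OCc2ccccc2)c1 | starting material
2 | 5-(benzyloxy)-2-iodophenol | Oc1cc(OCc2ccccc2)ccc1I | intermediate
3 | 4-(benzyloxy)-3-methoxybenzaldehyde (O-benzylvanillin) | COc1cc(C=O)ccc1OCc1ccccc1 | starting material
4 | 1-(benzyloxy)-4-ethynyl-2-methoxybenzene | C#Cc1ccc(OCc2ccccc2)c(OC)c1 | intermediate
5 | carbon monoxide | [C-]#[O+] | starting material
6 | 1-[4-(benzyloxy)-2-hydroxyphenyl]-3-[4-(benzyloxy)-3-methoxyphenyl]prop-2-yn-1-one | COc1cc(C#CC(=O)c2ccc(OCc3ccccc3)cc2O)ccc1OCc1ccccc1 | intermediate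
7 | (2E)-1-[4-(benzyloxy)-2-hydroxyphenyl]-3-[4-(benzyloxy)-3-methoxyphenyl]-3-(diethylamino)prop-2-en-1-one (drawn as the E isomer; the geometry is not decisive) | CCN(CC)/C(=C/C(=O)c1ccc(OCc2ccccc2)cc1O)c1ccc(OCc2ccccc2)c(OC)c1 | intermediate
8 | 7-(benzyloxy)-2-[4-(benzyloxy)-3-methoxyphenyl]-4H-chromen-4-one | COc1cc(-c2cc(=O)c3ccc(OCc4ccccc4)cc3o2)ccc1OCc1ccccc1 | intermediate
9 | 7-(benzyloxy)-2-[4-(benzyloxy)-3-methoxyphenyl]-2,3-epoxy-2,3-dihydro-4H-chromen-4-one (cis-fused epoxide, racemic, one enantiomer drawn) | COc1cc([C@@]23O[C@@H]2C(=O)c2ccc(OCc4ccccc4)cc2O3)ccc1OCc1ccccc1 | intermediate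
10 | 7-(benzyloxy)-2-[4-(benzyloxy)-3-methoxyphenyl]-3-hydroxy-4H-chromen-4-one | COc1cc(-c2oc3cc(OCc4ccccc4)ccc3c(=O)c2O)ccc1OCc1ccccc1 | intermediate
11 | 3,7-dihydroxy-2-(4-hydroxy-3-methoxyphenyl)-4H-chromen-4-one (geraldol) | COc1cc(-c2oc3cc(O)ccc3c(=O)c2O)ccc1O | intermediate
12 | tris(pyridinium) 2-[3-methoxy-4-(sulfonatooxy)phenyl]-4-oxo-4H-chromene-3,7-diyl bis(sulfate) | COc1cc(-c2oc3cc(OS(=O)(=O)[O-])ccc3c(=O)c2OS(=O)(=O)[O-])ccc1OS(=O)(=O)[O-].c1cc[nH+]cc1.c1cc[nH+]cc1.c1cc[nH+]cc1 | intermediate
13 | 2-methoxy-4-[4-oxo-3,7-bis(sulfooxy)-4H-chromen-2-yl]phenyl hydrogen sulfate | COc1cc(-c2oc3cc(OS(=O)(=O)O)ccc3c(=O)c2OS(=O)(=O)O)ccc1OS(=O)(=O)O | target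

**Step count and risks**
Total step count: 6. Longest linear sequence: 5 (steps 1, 3, 4, 5, 6 or steps 2, 3, 4, 5, 6).

Steps most likely to fail:

1. Step 3. The coupling may proceed without CO uptake and then cyclise to a benzofuran, the ynone may close in the five-membered mode, or oxidative addition to the electron-rich aryl iodide may be slow. The fallback sets out from aldehyde 3 and returns at flavone 8. Claisen–Schmidt condensation of 3 with commercial 1-[4-(benzyloxy)-2-hydroxyphenyl]ethanone (KOH, EtOH, rt) should give the chalcone (2E)-1-[4-(benzyloxy)-2-hydroxyphenyl]-3-[4-(benzyloxy)-3-methoxyphenyl]prop-2-en-1-one F1. Oxidative cyclisation of F1 with catalytic I2 in DMSO at 130 °C should then give 8.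

2. Step 4. The dioxirane may oxidise the benzylic positions of the ethers, epoxidation of the electron-poor enone double bond may stall, or the epoxide may rearrange under acid along a path other than to the flavonol. The fallback sets out from flavone 8 and returns at flavonol 10. Deprotonation at C3 with LiN(iPr)2 in THF at −78 °C should give {7-(benzyloxy)-2-[4-(benzyloxy)-3-methoxyphenyl]-4-oxo-4H-chromen-3-yl}lithium F2. Trapping with B(OMe)3 gives lithium {7-(benzyloxy)-2-[4-(benzyloxy)-3-methoxyphenyl]-4-oxo-4H-chromen-3-yl}trimethoxyborate F3, and oxidation of the carbon–boron bond in the same flask with H2O2/AcOH should give 10.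

3. Step 6. Sulfation of the hydrogen-bonded 3-hydroxyl may remain incomplete, and sulfate may be lost by hydrolysis while the very polar product is purified and acidified. The fallback sets out from triol 11 and returns at target 13. Treatment with 2,2,2-trichloroethyl chlorosulfate, Et3N and DMAP in THF should give the neutral triester 2-{3-methoxy-4-[(2,2,2-trichloroethoxy)sulfonyloxy]phenyl}-4-oxo-4H-chromene-3,7-diyl bis(2,2,2-trichloroethyl) bis(sulfate) F4, which can be chromatographed on silica. Reductive removal of the trichloroethyl groups with Zn dust and HCO2NH4 in MeOH should give triammonium 2-[3-methoxy-4-(sulfonatooxy)phenyl]-4-oxo-4H-chromene-3,7-diyl bis(sulfate) F5, and cold cation exchange on sulfonic acid resin (H+ form) gives 13.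

**Further compounds**
F1 | step 3 | (2E)-1-[4-(benzyloxy)-2-hydroxyphenyl]-3-[4-(benzyloxy)-3-methoxyphenyl]prop-2-en-1-one | COc1cc(/C=C/C(=O)c2ccc(OCc3ccccc3)cc2O)ccc1OCc1ccccc1
F2 | step 4 | {7-(benzyloxy)-2-[4-(benzyloxy)-3-methoxyphenyl]-4-oxo-4H-chromen-3-yl}lithium | [Li]c1c(-c2ccc(OCc3ccccc3)c(OC)c2)oc2cc(OCc3ccccc3)ccc2c1=O
F3 | step 4 | lithium {7-(benzyloxy)-2-[4-(benzyloxy)-3-methoxyphenyl]-4-oxo-4H-chromen-3-yl}trimethoxyborate | [Li+].CO[B-](OC)(OC)c1c(-c2ccc(OCc3ccccc3)c(OC)c2)oc2cc(OCc3ccccc3)ccc2c1=O
F4 | step 6 | 2-{3-methoxy-4-[(2,2,2-trichloroethoxy)sulfonyloxy]phenyl}-4-oxo-4H-chromene-3,7-diyl bis(2,2,2-trichloroethyl) bis(sulfate) | COc1cc(-c2oc3cc(OS(=O)(=O)OCC(Cl)(Cl)Cl)ccc3c(=O)c2OS(=O)(=O)OCC(Cl)(Cl)Cl)ccc1OS(=O)(=O)OCC(Cl)(Cl)Cl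
F5 | step 6 | triammonium 2-[3-methoxy-4-(sulfonatooxy)phenyl]-4-oxo-4H-chromene-3,7-diyl bis(sulfate) | COc1cc(-c2oc3cc(OS(=O)(=O)[O-])ccc3c(=O)c2OS(=O)(=O)[O-])ccc1OS(=O)(=O)[O-].[NH4+].[NH4+].[NH4+]
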